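**Retrosynthetic overview**
1. The target comes from its C1 silyl ether, made by a C13–C14 sp3–sp2 Negishi coupling of an east alkylzinc (lactone half) with a west dienyl iodide (oxolane–ketone half).
2. The west dienyl iodide comes from a C9–C10 nickel-catalysed stereoconvergent alkenylation of an α-bromo ethyl ketone with a silyl-capped dienylzinc linchpin (sets C9), then iododesilylation.
3. The bromo ketone comes from an oxolane built by Shi epoxidation and 5-exo epoxide opening of an anti,anti crotylation product (sets quaternary C3), whose chain comes from a Roche-ester zinc homoenolate and a Z-vinyl iodide (Negishi).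
4. The east half comes from a C17–C18 Stille coupling of a Z-vinyl iodide (Roche ester, Zhao–Wittig) with a stannyl dihydropyranone (Brown crotylation, acryloylation, ring-closing metathesis); both crotylations draw on one batch of (E)-crotylborane made from (E)-but-2-ene.
5. Ring order: oxolane first (west), dihydropyranone second (east); both rings are closed before the three fragment couplings.

Assumption: the target is taken exactly as the SMILES encodes it, numbered C1 (CH2OH) to C19 (alkene CH on the lactone): 3R,5R,6R,7R,9R,15R; 10E,12E,16Z,18E; lactone 5S,6R (trans). TBS = tert-butyldimethylsilyl. Steps 7 and 22 are run side by side, so that the single batch of crotylborane 11 from step 6 is consumed at once.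

**West fragment**

Step 1
Reactants: 1 but-2-yn-1-ol
Product: 2 (2Z)-3-iodobut-2-en-1-ol
Conditions: NaAlH2(OCH2CH2OMe)2, THF, 0 °C to rt; then I2, −78 to 0 °C
Reagents that add atoms: iodine, II
Why: The alkoxide directs trans-hydroalumination with aluminium on C3, and iodinolysis with retention gives the Z vinyl iodide (directed hydroalumination–iodination).

Step 2
Reactants: 2 (2Z)-3-iodobut-2-en-1-ol
Product: 3 tert-butyl{[(2Z)-3-iodobut-2-en-1-yl]oxy}dimethylsilane
Conditions: TBSCl, imidazole, CH2Cl2, rt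
Reagents that add atoms: tert-butyldimethylsilyl chloride, CC(C)(C)[Si](C)(C)Cl
Why: Routine silylation protects the future C1 hydroxyl until the last step.

Step 3
Reactants: 4 methyl (2R)-3-hydroxy-2-methylpropanoate (Roche ester)
Product: 5 methyl (2S)-3-iodo-2-methylpropanoate
Conditions: I2, PPh3, imidazole, CH2Cl2, 0 °C to rt
Reagents that add atoms: iodine, II
Why: Appel-type iodination at the primary carbon leaves the stereocentre (future C5) untouched; the descriptor changes only through CIP priority.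

Step 4
Reactants: 5 methyl (2S)-3-iodo-2-methylpropanoate and 3 tert-butyl{[(2Z)-3-iodobut-2-en-1-yl]oxy}dimethylsilane
Product: 7 methyl (2R,4Z)-6-(TBSO)-2,4-dimethylhex-4-enoate, via zinc homoenolate 6 (not isolated)
Conditions: Zn dust (activated with BrCH2CH2Br, Me3SiCl), DMF, rt; then 3, Pd2(dba)3 (2.5 mol%), P(o-tol)3 (10 mol%), rt to 40 °C
Reagents that add atoms: none
Why: The β-zincio ester cannot eliminate or epimerise, and the Negishi sp3–sp2 coupling forms C3–C4 with retention of the Z alkene.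

Step 5
Reactants: 7 methyl (2R,4Z)-6-(TBSO)-2,4-dimethylhex-4-enoate
Product: 8 (2R,4Z)-6-(TBSO)-2,4-dimethylhex-4-enal
Conditions: i-Bu2AlH (1.05 equiv), CH2Cl2, −78 °C; aq. KNaC4H4O6 work-up; used crude
Reagents that add atoms: none
Why: The tetrahedral aluminium hemiacetal is stable at −78 °C, so partial ester reduction stops at the aldehyde without epimerising C5.

Step 6
Reactants: 9 (E)-but-2-ene
Product: 11 (E)-but-2-en-1-ylbis(isopinocampheyl)borane of the (+)-α-pinene series, via crotylpotassium 10 (not isolated)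
Conditions: 9 (excess), KOt-Bu, n-BuLi, THF, −78 to −45 °C, 10 min; (−)-Ipc2BOMe, Et2O, −78 °C, 30 min; BF3·OEt2, −78 °C; one batch, kept at −78 °C and divided by cannula at once between the flasks of steps 7 and 22
Reagents that add atoms: (−)-B-methoxydiisopinocampheylborane, COB([C@@H]1C[C@@H]2C[C@H]([C@H]1C)C2(C)C)[C@@H]1C[C@@H]2C[C@H]([C@H]1C)C2(C)C
Why: Schlosser-base metalation of (E)-but-2-ene gives (E)-crotylpotassium, which keeps its geometry below −45 °C; transfer to boron and removal of methoxide by BF3·OEt2 give the (E)-crotylborane, which does not undergo 1,3-boratropic isomerisation at −78 °C (Brown crotylborane preparation).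

Step 7
Reactants: 8 (2R,4Z)-6-(TBSO)-2,4-dimethylhex-4-enal and 11 (E)-but-2-en-1-ylbis(isopinocampheyl)borane of the (+)-α-pinene series
Product: 12 (3S,4R,5R,7Z)-9-(TBSO)-3,5,7-trimethylnona-1,7-dien-4-ol
Conditions: 11 (1.5 equiv, cold THF–Et2O solution from step 6), then 8 in THF, −78 °C, 4 h; NaOH, H2O2, 0 °C to rt
Reagents that add atoms: none
Why: Brown crotylboration through a chair Zimmerman–Traxler transition state: the E-crotyl unit gives the 6,7-anti pair, and the borane of the (+)-α-pinene series attacks the aldehyde Si face under reagent control, giving the 5,6-anti (anti-Felkin) relationship (C6 R, C7 as in the target).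

Step 8
Reactants: 12 (3S,4R,5R,7Z)-9-(TBSO)-3,5,7-trimethylnona-1,7-dien-4-ol
Product: 14 (1R)-1-{(2R,4R,5R)-5-[(2S)-but-3-en-2-yl]-2,4-dimethyloxolan-2-yl}-2-(TBSO)ethan-1-ol, via epoxide 13 (not isolated)
Conditions: D-fructose-derived Shi ketone (30 mol%), Oxone (2KHSO5·KHSO4·K2SO4), K2CO3, Bu4NHSO4, MeCN–CH2(OMe)2–aq. buffer pH 10.5, 0 °C; then CSA (10 mol%), CH2Cl2, 0 °C
Reagents that add atoms: potassium peroxymonosulfate, [K+].[O-]S(=O)(=O)OO
Why: Shi epoxidation of the trisubstituted alkene (spiro transition state) gives the (2S,3R)-epoxide, and acid-promoted 5-exo-tet attack of the C6 hydroxyl on the tertiary carbon with inversion closes the oxolane and sets quaternary C3 as R.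

Step 9
Reactants: 14 (1R)-1-{(2R,4R,5R)-5-[(2S)-but-3-en-2-yl]-2,4-dimethyloxolan-2-yl}-2-(TBSO)ethan-1-ol
Product: 15 O-[(1R)-1-{(2R,4R,5R)-5-[(2S)-but-3-en-2-yl]-2,4-dimethyloxolan-2-yl}-2-(TBSO)ethyl] O-phenyl carbonothioate
Conditions: PhOC(S)Cl, pyridine, DMAP, CH2Cl2, rt
Reagents that add atoms: O-phenyl carbonochloridothioate, S=C(Cl)Oc1ccccc1
Why: Neutral acylation gives the thionocarbonate needed for Barton–McCombie deoxygenation without silyl migration.

Step 10
Reactants: 15 O-phenyl thionocarbonate of 14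
Product: 16 tert-butyl(2-{(2R,4R,5R)-5-[(2S)-but-3-en-2-yl]-2,4-dimethyloxolan-2-yl}ethoxy)dimethylsilane
Conditions: Bu3SnH (3 equiv, 0.5 M), AIBN, toluene, 90 °C
Reagents that add atoms: none
Why: Barton–McCombie radical deoxygenation removes the C2 oxygen; concentrated stannane outruns 6-exo cyclisation onto the vinyl group and no stereocentre is touched.

Step 11
Reactants: 16 tert-butyl(2-{(2R,4R,5R)-5-[(2S)-but-3-en-2-yl]-2,4-dimethyloxolan-2-yl}ethoxy)dimethylsilane
Product: 17 (2R)-2-{(2R,3R,5R)-5-[2-(TBSO)ethyl]-3,5-dimethyloxolan-2-yl}propanal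
Conditions: O3, CH2Cl2, −78 °C; then PPh3, −78 °C to rt; used crude
Reagents that add atoms: ozone, [O-][O+]=O
Why: Ozonolysis with reductive work-up cleaves the only alkene to the C8 aldehyde under neutral conditions that keep C7.

Step 12
Reactants: 17 (2R)-2-{(2R,3R,5R)-5-[2-(TBSO)ethyl]-3,5-dimethyloxolan-2-yl}propanal
Product: 18 (2S,3RS)-2-{(2R,3R,5R)-5-[2-(TBSO)ethyl]-3,5-dimethyloxolan-2-yl}pentan-3-ol
Conditions: EtMgBr, THF, −78 °C
Reagents that add atoms: ethylmagnesium bromide, CC[Mg]Br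
Why: Grignard addition installs C9 and its methyl; the C8 carbinol configuration is irrelevant because it is oxidised next.

Step 13
Reactants: 18 (2S,3RS)-2-{(2R,3R,5R)-5-[2-(TBSO)ethyl]-3,5-dimethyloxolan-2-yl}pentan-3-ol
Product: 19 (2R)-2-{(2R,3R,5R)-5-[2-(TBSO)ethyl]-3,5-dimethyloxolan-2-yl}pentan-3-one
Conditions: Dess–Martin periodinane, NaHCO3, CH2Cl2, rt
Reagents that add atoms: none
Why: Buffered Dess–Martin oxidation gives the ethyl ketone without epimerising C7 or opening the β-alkoxy ketone.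

Step 14
Reactants: 19 (2R)-2-{(2R,3R,5R)-5-[2-(TBSO)ethyl]-3,5-dimethyloxolan-2-yl}pentan-3-one
Product: 21 (2RS,4R)-2-bromo-4-{(2R,3R,5R)-5-[2-(TBSO)ethyl]-3,5-dimethyloxolan-2-yl}pentan-3-one, via silyl enol ether 20 (not isolated)
Conditions: LiN(SiMe3)2, Me3SiCl (internal quench), THF, −78 °C; then NBS, −78 to 0 °C
Reagents that add atoms: N-bromosuccinimide, O=C1CCC(=O)N1Br
Why: Kinetic deprotonation at the unhindered CH2 (C9) is trapped as the silyl enol ether and brominated; neither the enol ether geometry nor the C9 epimer ratio matters for the next step.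

**Linchpin**

Step 15
Reactants: 22 [(E)-2-bromoethenyl]trimethylsilane and 23 ethynyltrimethylsilane
Product: 24 (E)-but-1-en-3-yne-1,4-diylbis(trimethylsilane)
Conditions: PdCl2(PPh3)2 (2 mol%), CuI (4 mol%), Et3N, THF, rt
Reagents that add atoms: none
Why: Sonogashira coupling proceeds with retention of the E vinyl geometry.

Step 16
Reactants: 24 (E)-but-1-en-3-yne-1,4-diylbis(trimethylsilane)
Product: 25 [(E)-but-1-en-3-yn-1-yl]trimethylsilane
Conditions: K2CO3 (0.2 equiv), MeOH, 0 °C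
Reagents that add atoms: none
Why: Methanolysis cleaves only the alkynyl C–Si bond and leaves the alkenylsilane (selective protodesilylation).

Step 17
Reactants: 25 [(E)-but-1-en-3-yn-1-yl]trimethylsilane
Product: 27 [(1E,3E)-4-iodo-3-methylbuta-1,3-dien-1-yl]trimethylsilane, via alkenylalane 26 (not isolated)
Conditions: Me3Al (2 equiv), Cp2ZrCl2 (0.25 equiv), CH2Cl2, 0 °C to rt; then I2, THF, −30 °C
Reagents that add atoms: trimethylaluminium, C[Al](C)C; iodine, II
Why: Negishi zirconium-catalysed syn-carboalumination puts methyl on the internal carbon (C11) and aluminium on C10, and iodinolysis with retention gives the E,E-dienyl iodide.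

**West–linchpin coupling**

Step 18
Reactants: 21 (2RS,4R)-2-bromo-4-{(2R,3R,5R)-5-[2-(TBSO)ethyl]-3,5-dimethyloxolan-2-yl}pentan-3-one and 27 [(1E,3E)-4-iodo-3-methylbuta-1,3-dien-1-yl]trimethylsilane
Product: 30 (2R,4R,5E,7E)-2-{(2R,3R,5R)-5-[2-(TBSO)ethyl]-3,5-dimethyloxolan-2-yl}-4,6-dimethyl-8-(trimethylsilyl)octa-5,7-dien-3-one, via dienyllithium 28 (not isolated), via dienylzinc chloride 29 (not isolated)
Conditions: 27, t-BuLi (2.05 equiv), Et2O, −78 °C; ZnCl2, THF, −78 to 0 °C; then 21, NiCl2·DME (10 mol%), chiral Ph-pybox (13 mol%) of the sense that gives 9R, DME–THF, −30 °C, 24 h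
Reagents that add atoms: none
Why: Proposed new method: a stereoconvergent nickel-catalysed Negishi alkenylation of an epimeric α-bromo dialkyl ketone with a β,β-disubstituted dienylzinc; a monovalent nickel–pybox species abstracts bromine from either C9 epimer to give a planar α-keto radical, the dienyl group moves from zinc to nickel, radical capture gives a trivalent nickel(alkyl)(alkenyl) complex whose chiral pocket fixes C9 as R before C–C reductive elimination, so both epimers funnel to one product and the C8 ketone arrives at its final oxidation level without base near C7/C9; the closest known reaction type is the nickel/pybox or nickel/bis(oxazoline) stereoconvergent Negishi arylation and organozirconium alkenylation of racemic α-bromo ketones, which has not been shown for dienylzinc reagents, for dialkyl ketones with an α′-stereocentre, or as a catalyst-controlled diastereoconvergent fragment coupling (the ligand enantiomer is confirmed on a model, since its antipode would give 9S).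

Step 19
Reactants: 30 (2R,4R,5E,7E)-2-{(2R,3R,5R)-5-[2-(TBSO)ethyl]-3,5-dimethyloxolan-2-yl}-4,6-dimethyl-8-(trimethylsilyl)octa-5,7-dien-3-one
Product: 31 (2R,4R,5E,7E)-2-{(2R,3R,5R)-5-[2-(TBSO)ethyl]-3,5-dimethyloxolan-2-yl}-8-iodo-4,6-dimethylocta-5,7-dien-3-one
Conditions: NIS, (CF3)2CHOH, 0 °C, 10 min, dark
Reagents that add atoms: N-iodosuccinimide, O=C1CCC(=O)N1I
Why: Ipso-iododesilylation through the β-silyl cation replaces silicon by iodine with retention of the E geometry at C13.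

**East fragment**

Step 20
Reactants: 32 prop-2-yn-1-ol
Product: 33 (2E)-3-(tributylstannyl)prop-2-en-1-ol
Conditions: Bu3SnH, AIBN (cat.), neat, 80 °C
Reagents that add atoms: tributyltin hydride, CCCC[SnH](CCCC)CCCC
Why: Radical hydrostannation under equilibrating conditions gives the thermodynamic E terminal vinylstannane.

Step 21
Reactants: 33 (2E)-3-(tributylstannyl)prop-2-en-1-ol
Product: 34 (2E)-3-(tributylstannyl)prop-2-enal
Conditions: MnO2, CH2Cl2, rt
Reagents that add atoms: none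
Why: Chemoselective allylic oxidation leaves the C–Sn bond intact.

Step 22
Reactants: 34 (2E)-3-(tributylstannyl)prop-2-enal and 11 (E)-but-2-en-1-ylbis(isopinocampheyl)borane of the (+)-α-pinene series
Product: 35 (1E,3S,4S)-4-methyl-1-(tributylstannyl)hexa-1,5-dien-3-ol
Conditions: 11 (1.3 equiv, second portion of the step 6 batch, cold THF–Et2O solution), then 34 in THF, −78 °C, 3 h; NaOH, H2O2, 0 °C
Reagents that add atoms: none
Why: Brown crotylboration with the same reagent: the E-crotyl chair transition state gives the anti pair and Si-face attack sets both lactone stereocentres (trans-5,6 after ring closure).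

Step 23
Reactants: 35 (1E,3S,4S)-4-methyl-1-(tributylstannyl)hexa-1,5-dien-3-ol and 36 prop-2-enoyl chloride
Product: 37 (1E,3S,4S)-4-methyl-1-(tributylstannyl)hexa-1,5-dien-3-yl prop-2-enoate
Conditions: i-Pr2NEt, DMAP (cat.), CH2Cl2, −20 to 0 °C
Reagents that add atoms: none
Why: Simple O-acylation sets up the diene for ring closure.

Step 24
Reactants: 37 (1E,3S,4S)-4-methyl-1-(tributylstannyl)hexa-1,5-dien-3-yl prop-2-enoate
Product: 38 (5S,6S)-5-methyl-6-[(E)-2-(tributylstannyl)ethenyl]-5,6-dihydro-2H-pyran-2-one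
Conditions: second-generation Grubbs catalyst RuCl2(=CHPh)(H2IMes)(PCy3) (5 mol%), CH2Cl2, 40 °C
Reagents that add atoms: none
Why: Ring-closing metathesis of the acrylate and the terminal vinyl group closes the dihydropyranone; the hindered vinylstannane does not take part.

Step 25
Reactants: 4 methyl (2R)-3-hydroxy-2-methylpropanoate
Product: 39 methyl (2R)-3-(TBSO)-2-methylpropanoate
Conditions: TBSCl, imidazole, DMF, rt
Reagents that add atoms: tert-butyldimethylsilyl chloride, CC(C)(C)[Si](C)(C)Cl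
Why: Routine silylation; the stereocentre becomes C15.

Step 26
Reactants: 39 methyl (2R)-3-(TBSO)-2-methylpropanoate
Product: 40 (2R)-3-(TBSO)-2-methylpropanal
Conditions: i-Bu2AlH, CH2Cl2, −78 °C; aq. KNaC4H4O6 work-up; used crude
Reagents that add atoms: none
Why: Partial ester reduction at −78 °C gives the configurationally labile aldehyde, which is used at once.

Step 27
Reactants: 41 1-bromopropane
Product: 42 triphenyl(propyl)phosphonium bromide
Conditions: PPh3, toluene, 110 °C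
Reagents that add atoms: triphenylphosphine, c1ccc(cc1)P(c1ccccc1)c1ccccc1
Why: SN2 quaternisation gives the Wittig salt.

Step 28
Reactants: 40 (2R)-3-(TBSO)-2-methylpropanal and 42 triphenyl(propyl)phosphonium bromide
Product: 46 tert-butyl{[(2S,3Z)-4-iodo-2-methylhex-3-en-1-yl]oxy}dimethylsilane, via ylide 43 (not isolated), via iodophosphonium iodide 44 (not isolated), via iodo ylide 45 (not isolated)
Conditions: 42, n-BuLi, THF, rt; I2, −78 °C; NaN(SiMe3)2, −20 °C; then 40, −78 °C to rt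
Reagents that add atoms: iodine, II
Why: Stork–Zhao-type Wittig olefination with the α-iodo ylide gives the trisubstituted vinyl iodide with iodine cis to the C15 chain (16Z after coupling).

Step 29
Reactants: 46 tert-butyl{[(2S,3Z)-4-iodo-2-methylhex-3-en-1-yl]oxy}dimethylsilane and 38 (5S,6S)-5-methyl-6-[(E)-2-(tributylstannyl)ethenyl]-5,6-dihydro-2H-pyran-2-one
Product: 47 (5S,6R)-6-[(1E,3Z,5S)-6-(TBSO)-3-ethyl-5-methylhexa-1,3-dien-1-yl]-5-methyl-5,6-dihydro-2H-pyran-2-one
Conditions: Pd2(dba)3 (5 mol%), AsPh3 (20 mol%), NMP, rt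
Reagents that add atoms: none
Why: Stille coupling forms C17–C18 with retention at both alkenes under neutral conditions that the lactone tolerates.

Step 30
Reactants: 47 (5S,6R)-6-[(1E,3Z,5S)-6-(TBSO)-3-ethyl-5-methylhexa-1,3-dien-1-yl]-5-methyl-5,6-dihydro-2H-pyran-2-one
Product: 48 (5S,6R)-6-[(1E,3Z,5S)-3-ethyl-6-hydroxy-5-methylhexa-1,3-dien-1-yl]-5-methyl-5,6-dihydro-2H-pyran-2-one
Conditions: HF·pyridine, pyridine, THF, 0 °C to rt
Reagents that add atoms: none
Why: Buffered fluoride desilylation frees the primary alcohol without touching lactone or diene.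

Step 31
Reactants: 48 (5S,6R)-6-[(1E,3Z,5S)-3-ethyl-6-hydroxy-5-methylhexa-1,3-dien-1-yl]-5-methyl-5,6-dihydro-2H-pyran-2-one
Product: 49 (5S,6R)-6-[(1E,3Z,5S)-3-ethyl-6-iodo-5-methylhexa-1,3-dien-1-yl]-5-methyl-5,6-dihydro-2H-pyran-2-one
Conditions: I2, PPh3, imidazole, CH2Cl2, 0 °C
Reagents that add atoms: iodine, II
Why: Appel-type iodination of the primary alcohol under near-neutral conditions.

**Endgame**

Step 32
Reactants: 49 (5S,6R)-6-[(1E,3Z,5S)-3-ethyl-6-iodo-5-methylhexa-1,3-dien-1-yl]-5-methyl-5,6-dihydro-2H-pyran-2-one and 31 (2R,4R,5E,7E)-2-{(2R,3R,5R)-5-[2-(TBSO)ethyl]-3,5-dimethyloxolan-2-yl}-8-iodo-4,6-dimethylocta-5,7-dien-3-one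
Product: 51 C1 TBS ether of the target, via alkylzinc iodide 50 (not isolated)
Conditions: 49 (1.3 equiv), Zn dust (activated), LiCl, THF, 35 °C; then 31, Pd(OAc)2 (5 mol%), SPhos (10 mol%), THF–NMP, rt
Reagents that add atoms: none
Why: LiCl-mediated zinc insertion tolerates the lactone, and the base-free Negishi sp3–sp2 coupling forms C13–C14 with retention of the E,E-diene while the C9 centre of the β,γ-unsaturated ketone survives.

Step 33
Reactants: 51 C1 TBS ether of the target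
Product: 52 (5S,6R)-6-[(1E,3Z,5R,7E,9E,11R,13R)-3-ethyl-13-[(2R,3R,5R)-5-(2-hydroxyethyl)-3,5-dimethyloxolan-2-yl]-5,9,11-trimethyl-12-oxotetradeca-1,3,7,9-tetraen-1-yl]-5-methyl-5,6-dihydro-2H-pyran-2-one (the target)
Conditions: HF·pyridine, pyridine, THF, 0 °C
Reagents that add atoms: none
Why: Buffered fluoride desilylation of the primary silyl ether is mild enough for the lactone and the epimerisable C7/C9 centres.

**Compound list**

1 | but-2-yn-1-ol | CC#CCO | starting material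
2 | (2Z)-3-iodobut-2-en-1-ol | C/C(I)=C/CO | intermediate
3 | tert-butyl{[(2Z)-3-iodobut-2-en-1-yl]oxy}dimethylsilane | C/C(I)=C/CO[Si](C)(C)C(C)(C)C | intermediate
4 | methyl (2R)-3-hydroxy-2-methylpropanoate | COC(=O)[C@H](C)CO | starting material
5 | methyl (2S)-3-iodo-2-methylpropanoate | COC(=O)[C@H](C)CI | intermediate
6 | iodo[(2S)-3-methoxy-2-methyl-3-oxopropyl]zinc | COC(=O)[C@H](C)C[Zn]I | intermediate
7 | methyl (2R,4Z)-6-(TBSO)-2,4-dimethylhex-4-enoate | COC(=O)[C@H](C)C/C(C)=C\CO[Si](C)(C)C(C)(C)C | intermediate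
8 | (2R,4Z)-6-(TBSO)-2,4-dimethylhex-4-enal | O=C[C@H](C)C/C(C)=C\CO[Si](C)(C)C(C)(C)C | intermediate
9 | (E)-but-2-ene | C/C=C/C | starting material
10 | (E)-but-2-en-1-ylpotassium | [K]C/C=C/C | intermediate
11 | (E)-but-2-en-1-ylbis(isopinocampheyl)borane of the (+)-α-pinene series | C/C=C/CB([C@@H]1C[C@@H]2C[C@H]([C@H]1C)C2(C)C)[C@@H]1C[C@@H]2C[C@H]([C@H]1C)C2(C)C | intermediate
12 | (3S,4R,5R,7Z)-9-(TBSO)-3,5,7-trimethylnona-1,7-dien-4-ol | C=C[C@H](C)[C@H](O)[C@H](C)C/C(C)=C\CO[Si](C)(C)C(C)(C)C | intermediate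
13 | (3S,4R,5R)-6-[(2S,3R)-3-(TBSO-methyl)-2-methyloxiran-2-yl]-3,5-dimethylhex-1-en-4-ol | C=C[C@H](C)[C@H](O)[C@H](C)C[C@]1(C)O[C@@H]1CO[Si](C)(C)C(C)(C)C | intermediate
14 | (1R)-1-{(2R,4R,5R)-5-[(2S)-but-3-en-2-yl]-2,4-dimethyloxolan-2-yl}-2-(TBSO)ethan-1-ol | C=C[C@H](C)[C@@H]1O[C@@](C)([C@H](O)CO[Si](C)(C)C(C)(C)C)C[C@H]1C | intermediate
15 | O-phenyl thionocarbonate of 14 | C=C[C@H](C)[C@@H]1O[C@@](C)([C@H](OC(=S)Oc2ccccc2)CO[Si](C)(C)C(C)(C)C)C[C@H]1C | intermediate
16 | tert-butyl(2-{(2R,4R,5R)-5-[(2S)-but-3-en-2-yl]-2,4-dimethyloxolan-2-yl}ethoxy)dimethylsilane | C=C[C@H](C)[C@@H]1O[C@@](C)(CCO[Si](C)(C)C(C)(C)C)C[C@H]1C | intermediate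
17 | (2R)-2-{(2R,3R,5R)-5-[2-(TBSO)ethyl]-3,5-dimethyloxolan-2-yl}propanal | O=C[C@H](C)[C@@H]1O[C@@](C)(CCO[Si](C)(C)C(C)(C)C)C[C@H]1C | intermediate
18 | (2S,3RS)-2-{(2R,3R,5R)-5-[2-(TBSO)ethyl]-3,5-dimethyloxolan-2-yl}pentan-3-ol | CCC(O)[C@H](C)[C@@H]1O[C@@](C)(CCO[Si](C)(C)C(C)(C)C)C[C@H]1C | intermediate
19 | (2R)-2-{(2R,3R,5R)-5-[2-(TBSO)ethyl]-3,5-dimethyloxolan-2-yl}pentan-3-one | CCC(=O)[C@H](C)[C@@H]1O[C@@](C)(CCO[Si](C)(C)C(C)(C)C)C[C@H]1C | intermediate
20 | (Z)-trimethylsilyl enol ether of 19 (C8=C9) | C/C=C(\O[Si](C)(C)C)[C@H](C)[C@@H]1O[C@@](C)(CCO[Si](C)(C)C(C)(C)C)C[C@H]1C | intermediate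
21 | (2RS,4R)-2-bromo-4-{(2R,3R,5R)-5-[2-(TBSO)ethyl]-3,5-dimethyloxolan-2-yl}pentan-3-one | CC(Br)C(=O)[C@H](C)[C@@H]1O[C@@](C)(CCO[Si](C)(C)C(C)(C)C)C[C@H]1C | intermediate
22 | [(E)-2-bromoethenyl]trimethylsilane | C[Si](C)(C)/C=C/Br | starting material
23 | ethynyltrimethylsilane | C#C[Si](C)(C)C | starting material
24 | (E)-but-1-en-3-yne-1,4-diylbis(trimethylsilane) | C[Si](C)(C)/C=C/C#C[Si](C)(C)C | intermediate
25 | [(E)-but-1-en-3-yn-1-yl]trimethylsilane | C[Si](C)(C)/C=C/C#C | intermediate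
26 | dimethyl[(1E,3E)-2-methyl-4-(trimethylsilyl)buta-1,3-dien-1-yl]alumane | C[Si](C)(C)/C=C/C(C)=C/[Al](C)C | intermediate
27 | [(1E,3E)-4-iodo-3-methylbuta-1,3-dien-1-yl]trimethylsilane | C[Si](C)(C)/C=C/C(C)=C/I | intermediate
28 | [(1E,3E)-2-methyl-4-(trimethylsilyl)buta-1,3-dien-1-yl]lithium | C[Si](C)(C)/C=C/C(C)=C/[Li] | intermediate
29 | chloro[(1E,3E)-2-methyl-4-(trimethylsilyl)buta-1,3-dien-1-yl]zinc | C[Si](C)(C)/C=C/C(C)=C/[Zn]Cl | intermediate
30 | (2R,4R,5E,7E)-2-{(2R,3R,5R)-5-[2-(TBSO)ethyl]-3,5-dimethyloxolan-2-yl}-4,6-dimethyl-8-(trimethylsilyl)octa-5,7-dien-3-one | C[Si](C)(C)/C=C/C(C)=C/[C@@H](C)C(=O)[C@H](C)[C@@H]1O[C@@](C)(CCO[Si](C)(C)C(C)(C)C)C[C@H]1C | intermediate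
31 | (2R,4R,5E,7E)-2-{(2R,3R,5R)-5-[2-(TBSO)ethyl]-3,5-dimethyloxolan-2-yl}-8-iodo-4,6-dimethylocta-5,7-dien-3-one | I/C=C/C(C)=C/[C@@H](C)C(=O)[C@H](C)[C@@H]1O[C@@](C)(CCO[Si](C)(C)C(C)(C)C)C[C@H]1C | intermediate
32 | prop-2-yn-1-ol | C#CCO | starting material
33 | (2E)-3-(tributylstannyl)prop-2-en-1-ol | CCCC[Sn](CCCC)(CCCC)/C=C/CO | intermediate
34 | (2E)-3-(tributylstannyl)prop-2-enal | CCCC[Sn](CCCC)(CCCC)/C=C/C=O | intermediate
35 | (1E,3S,4S)-4-methyl-1-(tributylstannyl)hexa-1,5-dien-3-ol | CCCC[Sn](CCCC)(CCCC)/C=C/[C@@H](O)[C@@H](C)C=C | intermediate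
36 | prop-2-enoyl chloride | C=CC(Cl)=O | starting material
37 | (1E,3S,4S)-4-methyl-1-(tributylstannyl)hexa-1,5-dien-3-yl prop-2-enoate | CCCC[Sn](CCCC)(CCCC)/C=C/[C@@H](OC(=O)C=C)[C@@H](C)C=C | intermediate
38 | (5S,6S)-5-methyl-6-[(E)-2-(tributylstannyl)ethenyl]-5,6-dihydro-2H-pyran-2-one | CCCC[Sn](CCCC)(CCCC)/C=C/[C@H]1OC(=O)C=C[C@@H]1C | intermediate
39 | methyl (2R)-3-(TBSO)-2-methylpropanoate | COC(=O)[C@H](C)CO[Si](C)(C)C(C)(C)C | intermediate
40 | (2R)-3-(TBSO)-2-methylpropanal | O=C[C@H](C)CO[Si](C)(C)C(C)(C)C | intermediate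
41 | 1-bromopropane | CCCBr | starting material
42 | triphenyl(propyl)phosphonium bromide | CCC[P+](c1ccccc1)(c1ccccc1)c1ccccc1.[Br-] | intermediate
43 | propylidenetriphenylphosphorane | CCC=P(c1ccccc1)(c1ccccc1)c1ccccc1 | intermediate
44 | (1-iodopropyl)triphenylphosphonium iodide | CCC(I)[P+](c1ccccc1)(c1ccccc1)c1ccccc1.[I-] | intermediate
45 | (1-iodopropylidene)triphenylphosphorane | CCC(I)=P(c1ccccc1)(c1ccccc1)c1ccccc1 | intermediate
46 | tert-butyl{[(2S,3Z)-4-iodo-2-methylhex-3-en-1-yl]oxy}dimethylsilane | CC/C(I)=C/[C@H](C)CO[Si](C)(C)C(C)(C)C | intermediate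
47 | (5S,6R)-6-[(1E,3Z,5S)-6-(TBSO)-3-ethyl-5-methylhexa-1,3-dien-1-yl]-5-methyl-5,6-dihydro-2H-pyran-2-one | CCC(=C/[C@H](C)CO[Si](C)(C)C(C)(C)C)/C=C/[C@H]1OC(=O)C=C[C@@H]1C | intermediate
48 | (5S,6R)-6-[(1E,3Z,5S)-3-ethyl-6-hydroxy-5-methylhexa-1,3-dien-1-yl]-5-methyl-5,6-dihydro-2H-pyran-2-one | CCC(=C/[C@H](C)CO)/C=C/[C@H]1OC(=O)C=C[C@@H]1C | intermediate
49 | (5S,6R)-6-[(1E,3Z,5S)-3-ethyl-6-iodo-5-methylhexa-1,3-dien-1-yl]-5-methyl-5,6-dihydro-2H-pyran-2-one | CCC(=C/[C@H](C)CI)/C=C/[C@H]1OC(=O)C=C[C@@H]1C | intermediate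
50 | {(2S,3Z,5E)-4-ethyl-2-methyl-6-[(2R,3S)-3-methyl-6-oxo-3,6-dihydro-2H-pyran-2-yl]hexa-3,5-dien-1-yl}(iodo)zinc | CCC(=C/[C@H](C)C[Zn]I)/C=C/[C@H]1OC(=O)C=C[C@@H]1C | intermediate
51 | (5S,6R)-6-[(1E,3Z,5R,7E,9E,11R,13R)-13-{(2R,3R,5R)-5-[2-(TBSO)ethyl]-3,5-dimethyloxolan-2-yl}-3-ethyl-5,9,11-trimethyl-12-oxotetradeca-1,3,7,9-tetraen-1-yl]-5-methyl-5,6-dihydro-2H-pyran-2-one | CCC(=C/[C@H](C)C/C=C/C(C)=C/[C@@H](C)C(=O)[C@H](C)[C@@H]1O[C@@](C)(CCO[Si](C)(C)C(C)(C)C)C[C@H]1C)/C=C/[C@H]1OC(=O)C=C[C@@H]1C | intermediate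
52 | (5S,6R)-6-[(1E,3Z,5R,7E,9E,11R,13R)-3-ethyl-13-[(2R,3R,5R)-5-(2-hydroxyethyl)-3,5-dimethyloxolan-2-yl]-5,9,11-trimethyl-12-oxotetradeca-1,3,7,9-tetraen-1-yl]-5-methyl-5,6-dihydro-2H-pyran-2-one | CCC(=C/[C@H](C)C/C=C/C(C)=C/[C@@H](C)C(=O)[C@H](C)[C@@H]1O[C@@](C)(CCO)C[C@H]1C)/C=C/[C@H]1OC(=O)C=C[C@@H]1C | target

**Totals and risks**

Total step count: 33. Longest linear sequence: 16 steps (1, 2, 4, 5, 7–14, 18, 19, 32, 33), which is less than half of the total.

Three steps most likely to fail: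

Step 18 (the proposed nickel alkenylation). Risks are debromination or enolisation of 21, homocoupling of the dienylzinc, and weak catalyst control next to the C7 stereocentre. The fallback uses known chemistry, sets out from aldehyde 17 and comes back at ketone 30. Commercial pent-3-yn-2-one is reduced by Noyori transfer hydrogenation (RuCl[(S,S)-TsDPEN](p-cymene), i-PrOH) to (2S)-pent-3-yn-2-ol F3, which is mesylated (MsCl, Et3N, CH2Cl2, −78 °C) to (2S)-pent-3-yn-2-yl methanesulfonate F4. Marshall propargylation of 17 with the allenylzinc made in situ from F4 (Pd(OAc)2, PPh3, Et2Zn, THF, −20 °C) gives the anti, Felkin-matched homopropargylic alcohol (2S,3R,4R)-2-{(2R,3R,5R)-5-[2-(TBSO)ethyl]-3,5-dimethyloxolan-2-yl}-4-methylhept-5-yn-3-ol F5, with C9 set by net inversion of the mesylate. Silylation (Me3SiCl, imidazole) gives the trimethylsilyl ether of F5 F6, so that hydrozirconation is sterically and not alkoxide directed. Cp2Zr(H)Cl (THF, 50 °C) then I2 gives the (5E)-6-iodohept-5-ene trimethylsilyl ether F7. Stille coupling with (E)-Bu3SnCH=CHSiMe3 (Pd2(dba)3, AsPh3, NMP) gives the dienylsilane trimethylsilyl ether F8. K2CO3 in MeOH frees the alcohol (2S,3R,4R,5E,7E)-2-{(2R,3R,5R)-5-[2-(TBSO)ethyl]-3,5-dimethyloxolan-2-yl}-4,6-dimethyl-8-(trimethylsilyl)octa-5,7-dien-3-ol F9, and Dess–Martin oxidation of F9 gives 30.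

Step 7 (anti,anti crotylboration under reagent control). The borane must override the Felkin preference of 8, so the diastereomer ratio may be modest. The fallback sets out from 8 and comes back at 12; the whole batch of 11 from step 6 then serves step 22 alone. Commercial (R)-but-3-yn-2-ol is mesylated to (2R)-but-3-yn-2-yl methanesulfonate F1. Marshall propargylation of 8 with the allenylzinc from F1 (Pd(OAc)2, PPh3, Et2Zn, THF, −20 °C) gives the anti,anti homopropargylic alcohol (3S,4R,5R,7Z)-9-(TBSO)-3,5,7-trimethylnon-7-en-1-yn-4-ol F2. Lindlar semihydrogenation (Pd/CaCO3 with Pb(OAc)2, quinoline, H2, EtOAc) of the terminal alkyne gives 12.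

Step 32 (late sp3–sp2 Negishi union of two advanced fragments). Risks are sluggish zinc insertion beside the lactone, protodezincation, and loss of the C9 configuration. The fallback sets out from 49 and 31 and comes back at 51. It is a nickel-catalysed reductive cross-electrophile coupling of the two iodides without a preformed organometallic (NiBr2·DME, 4,4′-di-tert-butyl-2,2′-bipyridine, Mn powder, NaI, DMA, rt): the alkyl radical from 49 is captured by the alkenylnickel species from 31. It makes no compound outside the list: none F0.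

**Further compounds**

F1 | step 7 | (2R)-but-3-yn-2-yl methanesulfonate | C#C[C@@H](C)OS(C)(=O)=O
F2 | step 7 | (3S,4R,5R,7Z)-9-(TBSO)-3,5,7-trimethylnon-7-en-1-yn-4-ol | C#C[C@H](C)[C@H](O)[C@H](C)C/C(C)=C\CO[Si](C)(C)C(C)(C)C
F3 | step 18 | (2S)-pent-3-yn-2-ol | C[C@H](O)C#CC
F4 | step 18 | (2S)-pent-3-yn-2-yl methanesulfonate | C[C@H](OS(C)(=O)=O)C#CC
F5 | step 18 | (2S,3R,4R)-2-{(2R,3R,5R)-5-[2-(TBSO)ethyl]-3,5-dimethyloxolan-2-yl}-4-methylhept-5-yn-3-ol | CC#C[C@@H](C)[C@@H](O)[C@H](C)[C@@H]1O[C@@](C)(CCO[Si](C)(C)C(C)(C)C)C[C@H]1C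
F6 | step 18 | trimethylsilyl ether of F5 | CC#C[C@@H](C)[C@@H](O[Si](C)(C)C)[C@H](C)[C@@H]1O[C@@](C)(CCO[Si](C)(C)C(C)(C)C)C[C@H]1C
F7 | step 18 | (5E)-6-iodohept-5-ene trimethylsilyl ether from F6 (iodine on C11) | C/C(I)=C\[C@@H](C)[C@@H](O[Si](C)(C)C)[C@H](C)[C@@H]1O[C@@](C)(CCO[Si](C)(C)C(C)(C)C)C[C@H]1C
F8 | step 18 | (5E,7E)-8-(trimethylsilyl)octa-5,7-diene trimethylsilyl ether from F7 | C[Si](C)(C)/C=C/C(C)=C/[C@@H](C)[C@@H](O[Si](C)(C)C)[C@H](C)[C@@H]1O[C@@](C)(CCO[Si](C)(C)C(C)(C)C)C[C@H]1C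
F9 | step 18 | (2S,3R,4R,5E,7E)-2-{(2R,3R,5R)-5-[2-(TBSO)ethyl]-3,5-dimethyloxolan-2-yl}-4,6-dimethyl-8-(trimethylsilyl)octa-5,7-dien-3-ol | C[Si](C)(C)/C=C/C(C)=C/[C@@H](C)[C@@H](O)[C@H](C)[C@@H]1O[C@@](C)(CCO[Si](C)(C)C(C)(C)C)C[C@H]1C
F0 | step 32 | none | none
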